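**Retrosynthetic overview**
1. The C13–C(=O) bond of the methoxalyl side chain is cut to the C13 ketone of 3-bromofascaplysin and the carbanion of an α-methoxy phosphonoacetate (a masked methoxalyl anion). Olefination followed by enol-ether hydrolysis gives the indole and the keto ester together, with no redox adjustment.
2. The N5–C4a bond comes from intramolecular SNAr quaternisation of 1-(4-bromo-2-fluorobenzoyl)-β-carboline.
3. The β-carboline comes from tryptamine and 4'-bromo-2'-fluoroacetophenone in one pot (Kornblum oxidation, Pictet–Spengler, aromatisation).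
4. Ring order: pyridine ring first, then the central five-membered ring (as the C13 ketone), which is aromatised to the indole in the last step.

Assumption: the target is flat and achiral (no stereocentre, no stereogenic axis), so there is no enantiomer to select; salts are drawn as ion pairs.

**Step 1**
Reactants: 1 tryptamine; 2 1-(4-bromo-2-fluorophenyl)ethan-1-one
Product: 6 aroyl-β-carboline (4-bromo-2-fluorophenyl)(9H-pyrido[3,4-b]indol-1-yl)methanone, via α-iodoketone 3 (not isolated), via arylglyoxal 4 (not isolated), via tetrahydro-β-carboline ketone 5 (not isolated)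
Conditions: I2 (0.8 equiv, promoter turned over by DMSO), DMSO, 110 °C, 1 h with 2 alone; then 1, 110 °C, 4 h
Reagents that add atoms: none
Why: Domino Kornblum oxidation/Pictet–Spengler/oxidative aromatisation: I2 α-iodinates 2, DMSO converts 3 into glyoxal 4, the aldehyde of 4 condenses with 1 and closes at indole C2 to give 5, and I2/DMSO dehydrogenates the new ring to the β-carboline; the transient C1 stereocentre of 5 is racemic and is erased on aromatisation.

**Step 2**
Reactants: 6 (4-bromo-2-fluorophenyl)(9H-pyrido[3,4-b]indol-1-yl)methanone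
Product: 8 3-bromofascaplysin chloride (3-bromo-13-oxo-12,13-dihydropyrido[1,2-a:3,4-b']diindol-5-ium chloride), via 3-bromofascaplysin fluoride 7 (not isolated)
Conditions: neat melt, 220 °C, 20 min, Ar; then HCl, MeOH, rt
Reagents that add atoms: hydrogen chloride, Cl
Why: Intramolecular SNAr quaternisation (addition–elimination): the pyridine nitrogen attacks the fluorine-bearing carbon, which is activated by the ortho ketone, and closes the five-membered ring, while the para bromine cannot be reached intramolecularly and stays; HCl exchanges fluoride for chloride; no stereocentre is formed.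

**Step 3**
Reactants: 8 3-bromofascaplysin chloride; 9 methyl 2-(dimethoxyphosphoryl)-2-methoxyacetate
Product: 12 methyl 2-(3-bromo-12H-pyrido[1,2-a:3,4-b']diindol-13-yl)-2-oxoacetate, via anhydro-base ketone 10 (not isolated), via enol ether 11 (not isolated)
Conditions: 9 (2.6 equiv), NaH (2.6 equiv), THF, 0 °C; then 8 in DMF, 0 °C → rt; then 1 M aq HCl, THF, rt
Reagents that add atoms: 9 methyl 2-(dimethoxyphosphoryl)-2-methoxyacetate, COC(C(=O)OC)P(=O)(OC)OC; water, O
Why: Proposed new method: the first equivalent of base removes the acidic N12–H to give anhydro-base 10, which should block the alkoxide-triggered C12b–C13 ring opening known for fascaplysin salts; the phosphonate carbanion of 9, a masked methoxalyl anion, then adds to the strained C13 ketone and the oxaphosphetane collapses to enol ether 11 (Horner–Wadsworth–Emmons olefination; closest known reaction types are HWE reactions of α-alkoxyphosphonoacetates with aldehydes and activated ketones to give α-keto-ester enol ethers, and the enolate addition of acetone to C13 of fascaplysin); N12-protonated 11 is the O-methyl oxocarbenium ion of the target, so aqueous acid replaces OMe by O and the five-membered ring becomes the aromatic indole; no stereocentre is formed.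

**Compound list**
1 | tryptamine, 2-(1H-indol-3-yl)ethan-1-amine | NCCc1c[nH]c2ccccc12 | starting material
2 | 1-(4-bromo-2-fluorophenyl)ethan-1-one | CC(=O)c1ccc(Br)cc1F | starting material
3 | 1-(4-bromo-2-fluorophenyl)-2-iodoethan-1-one | O=C(CI)c1ccc(Br)cc1F | intermediate
4 | 2-(4-bromo-2-fluorophenyl)-2-oxoacetaldehyde | O=CC(=O)c1ccc(Br)cc1F | intermediate
5 | (4-bromo-2-fluorophenyl)(2,3,4,9-tetrahydro-1H-pyrido[3,4-b]indol-1-yl)methanone, racemic | O=C(c1ccc(Br)cc1F)C1NCCc2c1[nH]c1ccccc21 | intermediate
6 | (4-bromo-2-fluorophenyl)(9H-pyrido[3,4-b]indol-1-yl)methanone | O=C(c1ccc(Br)cc1F)c1nccc2c1[nH]c1ccccc21 | intermediate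
7 | 3-bromo-13-oxo-12,13-dihydropyrido[1,2-a:3,4-b']diindol-5-ium fluoride | O=C1c2ccc(Br)cc2-[n+]2ccc3c4ccccc4[nH]c3c12.[F-] | intermediate
8 | 3-bromo-13-oxo-12,13-dihydropyrido[1,2-a:3,4-b']diindol-5-ium chloride (3-bromofascaplysin chloride) | O=C1c2ccc(Br)cc2-[n+]2ccc3c4ccccc4[nH]c3c12.[Cl-] | intermediate
9 | methyl 2-(dimethoxyphosphoryl)-2-methoxyacetate | COC(C(=O)OC)P(=O)(OC)OC | starting material
10 | 3-bromopyrido[1,2-a:3,4-b']diindol-13-one, neutral anhydro-base (N12 deprotonated) | O=C1c2ccc(Br)cc2N2C=CC3=C4C=CC=CC4=NC3=C12 | intermediate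
11 | methyl 2-(3-bromo-13H-pyrido[1,2-a:3,4-b']diindol-13-ylidene)-2-methoxyacetate, neutral anhydro-base, E/Z mixture (geometry lost in the next event) | COC(=O)C(OC)=C1c2ccc(Br)cc2N2C=CC3=C4C=CC=CC4=NC3=C12 | intermediate
12 | methyl 2-(3-bromo-12H-pyrido[1,2-a:3,4-b']diindol-13-yl)-2-oxoacetate (3-bromohomofascaplysin B), achiral | COC(=O)C(=O)c1c2ccc(Br)cc2n2ccc3c4ccccc4[nH]c3c12 | target

**Totals**
Total step count: 3. Longest linear sequence: 3 (1 + 2 → 6 → 8 → 12; 9 is bought). Compounds 1, 2 and 9 are inexpensive catalogue chemicals.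

**Steps most likely to fail, with fallbacks**

Step 3 (highest risk). The anhydro-base 10 may be too electron-rich for the hindered phosphonate carbanion, the carbanion may add to C6 of the pyridinium ring, or the adduct may revert or ring-open. The fallback makes the same bond stepwise by aldol addition and a separate elimination, and sets out from 8. The lithium enolate of methyl methoxyacetate (LDA, THF, −78 °C, 2.2 equiv, the first equivalent again forming 10) adds to C13 in the way acetone does in homofascaplysin A. Acidic work-up (HCl, MeOH) gives the carbinol salt 3-bromo-13-(1,2-dimethoxy-2-oxoethyl)-13-hydroxy-12,13-dihydropyrido[1,2-a:3,4-b']diindol-5-ium chloride F1. O-Acetylation (Ac2O, DMAP, pyridine, rt) gives 13-acetoxy-3-bromo-13-(1,2-dimethoxy-2-oxoethyl)-12,13-dihydropyrido[1,2-a:3,4-b']diindol-5-ium chloride F2. DBU (2.2 equiv, MeCN, 0 °C → rt) then removes the N–H and α-ester protons and expels acetate (E1cB). This comes back to the route at 11, which is hydrolysed to 12 by the acid work-up of step 3.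

Step 1. The free amine of 1 can attack the ketone-activated C–F bond of 2 or 4 at 110 °C, and aromatisation of 5 may stop short. The fallback builds the carboline by amide formation, Bischler–Napieralski cyclisation and oxidation instead, and sets out from 1. EDC/HOBt coupling with purchased 2-(4-bromo-2-fluorophenyl)acetic acid gives N-[2-(1H-indol-3-yl)ethyl]-2-(4-bromo-2-fluorophenyl)acetamide F3. POCl3 (MeCN, reflux) gives 1-(4-bromo-2-fluorobenzyl)-4,9-dihydro-3H-pyrido[3,4-b]indole F4. MnO2 (CHCl3, reflux) oxidises the doubly activated benzylic CH2 to the ketone and dehydrogenates the ring, coming back to the route at 6.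

Step 2. Fluoride set free at 220 °C can deprotonate N9–H and divert the closure to N9 (six-membered ring), or attack the para C–Br bond. The fallback replaces thermal SNAr by a copper-catalysed Ullmann-type N-arylation with iodide as leaving group, and sets out from 1. The step 1 conditions with purchased 1-(4-bromo-2-iodophenyl)ethan-1-one give (4-bromo-2-iodophenyl)(9H-pyrido[3,4-b]indol-1-yl)methanone F5. CuI (10 mol %, DMF, 120 °C) inserts selectively into C–I over C–Br and closes the ring to 3-bromo-13-oxo-12,13-dihydropyrido[1,2-a:3,4-b']diindol-5-ium iodide F6, with no basic fluoride present. F6 is used directly in step 3, where the first equivalent of base converts it into 10, the point at which the fallback comes back to the route.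

**Further compounds**
F1 | step 3 | 3-bromo-13-(1,2-dimethoxy-2-oxoethyl)-13-hydroxy-12,13-dihydropyrido[1,2-a:3,4-b']diindol-5-ium chloride, racemic diastereomer mixture | COC(=O)C(OC)C1(O)c2ccc(Br)cc2-[n+]2ccc3c4ccccc4[nH]c3c12.[Cl-]
F2 | step 3 | 13-acetoxy-3-bromo-13-(1,2-dimethoxy-2-oxoethyl)-12,13-dihydropyrido[1,2-a:3,4-b']diindol-5-ium chloride, racemic diastereomer mixture | COC(=O)C(OC)C1(OC(C)=O)c2ccc(Br)cc2-[n+]2ccc3c4ccccc4[nH]c3c12.[Cl-]
F3 | step 1 | N-[2-(1H-indol-3-yl)ethyl]-2-(4-bromo-2-fluorophenyl)acetamide | O=C(Cc1ccc(Br)cc1F)NCCc1c[nH]c2ccccc12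
F4 | step 1 | 1-(4-bromo-2-fluorobenzyl)-4,9-dihydro-3H-pyrido[3,4-b]indole | Fc1cc(Br)ccc1CC1=NCCc2c1[nH]c1ccccc21
F5 | step 2 | (4-bromo-2-iodophenyl)(9H-pyrido[3,4-b]indol-1-yl)methanone | O=C(c1ccc(Br)cc1I)c1nccc2c1[nH]c1ccccc21
F6 | step 2 | 3-bromo-13-oxo-12,13-dihydropyrido[1,2-a:3,4-b']diindol-5-ium iodide | O=C1c2ccc(Br)cc2-[n+]2ccc3c4ccccc4[nH]c3c12.[I-]
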